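The readings stem from a simulated flask for an exercise; noise was put on by code.

| flask | starting material | solid second substrate | enzyme | remark | time |
|---|---|---|---|---|---|
| summer | 0.050 M | 0.21 M | 5 µM | run made earlier |  |
| noon | 0.050 M | 0.90 M | 5 µM | run made earlier |  |
| Wednesday's | 0.050 M | 0.0500 M | 5.0 µM |  | 3.0 h |
| Monday's | 0.050 M | 0.100 M | 5.0 µM |  | 3.0 h |
| Tuesday's | 0.050 M | 0.200 M | 5.0 µM |  | 3.0 h |
| Thursday's | 0.050 M | 0.400 M | 5.0 µM |  | 3.0 h |
| Sunday's | 0.050 M | 0.800 M | 5.0 µM |  | 3.0 h |

| run | time / min | target / % |
|---|---|---|
| summer | 25.0 | 51.4 |
| summer | 50.0 | 77.8 |
| summer | 80.0 | 86.0 |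
| summer | 90.0 | 87.3 |
| summer | 120 | 88.2 |
| noon | 25.0 | 51.8 |
| noon | 50.0 | 78.5 |
| noon | 80.0 | 87.5 |
| noon | 90.0 | 86.9 |
| noon | 120 | 88.1 |

(standard deviation of a reading: 0.5 percentage points)

- in percentages every species weighs as the starting material in it: one spent catalyst or homo dimer counts as two
- as a solid, counted per litre of solution: solid second substrate
- reactions considered so far: starting material + enzyme <-> starting complex; second substrate + starting complex <-> ternary complex; ternary complex -> enzyme + target; solid second substrate <-> second substrate; 2 ternary complex -> spent catalyst; 2 starting material -> homo dimer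
- at the start none of the solid second substrate is in solution
- "hardly changes" means that all values lie within two and a half points (for a concentration: within two and a half percent of the largest)

- [target] at the end for Wednesday's, Monday's, Tuesday's, Thursday's, Sunday's, in this order
- the course of these numbers from the first flask to the last (hardly changes / falls all the way / rises, then falls / rises all the way / falls, then rises)

1. The easy step comes first: the target levels off. The summer run stands at 88.2 % after 120 min and the noon run at 88.1 %, so I read the plateau as c(target) = 0.0441 M.

2. The curve starts steep. In the summer run c(target) climbs at 1.03 mM/min over the first 25.0 min, then at 0.528 mM/min over the next interval, half the first slope, so the bend has begun.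

3. Between those two readings the distance to the plateau falls from 37 percentage points to 10 points, which means it halves every 13.7 min. I carry this gap half-life, the time in which the distance of the target from its plateau halves.

4. I test it on a later reading. Counted on from 50.0 min, it gives a gap of 2.3 points at 80.0 min, and the summer run reads 2.2 points. The noon run, with 0.90 M of solid second substrate against 0.21 M, gives 13.0 min.

5. Each new flask runs 3.0 h, which is 13.1 gap half-lives. Wednesday's flask lies below the earlier loadings, but its 0.0500 M of solid still exceeds the plateau by 0.00590 M. So I reckon 0.0441 M in each flask, a flat row.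

The forecast differs from me at Wednesday's flask, with 0.0435 M there and 0.044 M in the others, course hardly changes, and says “I expect a flat row”.

The flasks give 0.0439 M, 0.0441 M, 0.0441 M, 0.0441 M and 0.0441 M: hardly changes.

    starting material + enzyme ⇌ starting complex (K = 37.1 /M, k = 607 /M/s)
    second substrate + starting complex ⇌ ternary complex (K = 14.7 /M, k = 7110 /M/s)
    ternary complex → enzyme + target (k = 35.2 /s)
    solid second substrate ⇌ second substrate, rate k4*(cs4 - [second substrate]) while solid is left; crystals form when [second substrate] > cs4 (solubility = 22.0 mM, k = 0.0105 /s)
    2 ternary complex → spent catalyst (k = 121 /M/s)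
    2 starting material → homo dimer (k = 0.00149 /M/s)

Sunday's flask has 0 % of its starting material left at 3.00 h, with 88.2 % as target and 11.8 % as homo dimer, after 13.1 gap half-lives. Wednesday's flask, its solid second substrate down to 0 % at 1.50 h, goes from 3.04 % to 0.238 % of starting material by 3.00 h, so over that stretch its remainder halves every 24.5 min, twice the gap half-life, and the stretch holds 3.68 of these.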